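Saturday's readings cannot tell a first-order leak from a second-order one: target goes from 32.7% at 25.0 min to 26.5% at 300 min, with a scatter of 1 percentage point on each reading, and either curve passes through that.

| setting | Saturday's | Friday's | flask |
|---|---|---|---|
| starting material | 0.10 M | 0.050 M | 0.10 M |
| remark | the very flask that is asked about, followed so far | run made earlier |  |
| time |  |  | 5.0 h |

| Saturday's: time / min | Saturday's: target / % | Friday's: time / min | Friday's: target / % |
|---|---|---|---|
| 25.0 | 32.7 | 3.00 | 43.7 |
| 50.0 | 33.5 | 6.00 | 36.7 |
| 80.0 | 30.0 | 10.0 | 35.0 |
| 150 | 30.1 | 12.0 | 35.2 |
| 300 | 26.5 | 15.0 | 35.0 |

(each reading ± 1 percentage point)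

- epsilon: at 5.0 h take out 90% of the target then present, then wait 2.5 h
- theta: at 5.0 h add starting material, 50.0% of the amount charged, then wait 2.5 h
- alpha: change nothing and wait 2.5 h more

- removed target is counted in
- additions bring no volume worth counting

* target, in percent of the starting material first charged, at 5.0 h
* what to do for the largest gain in target; "none" if nothing gains more than 2 percentage points (epsilon / theta / alpha / none)
* target present, with what was taken out counted in, in percent of the starting material first charged, after epsilon
* target present, with what was taken out counted in, in percent of the starting material first charged, after theta

Two chemists read Friday's flat 35.0% as a fast partition: target is a share φ of a pool that redistributes within minutes. They part on how the pool leaks. The first takes a first-order leak, L = ln(first reading/last reading)/(time between) = 7.64 × 10⁻⁴ /min.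

The second sees Saturday's run, at twice the concentration, stand lower than Friday's, which at this scatter is a hint, and takes a leak second-order in the pool. The quantity carried is the leak coefficient s, the growth of 1/y per minute, with y the target as a fraction of the charge: s = 0.00260 /min at Saturday's concentration.

I reckon with the second, taking φ as Friday's plateau and the target now as the last reading. Epsilon takes out 23.9%, and the remaining pool repartitions to 18.2%. Adding s times 2.5 h to 1/y then gives a total of 40.8%. Theta lifts target to 44.0%, and the same wait leaves 37.6%. Epsilon leads by 3.2 points, more than the 0.8 points that L gives on the same steps.

The forecast, on the first-order side, says 26.7% now, 40.4% after epsilon and 38.7% after theta, choosing epsilon since “removed target is protected from the leak”.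

The simulation gives 25.9%, 39.5% and 36.4%, so epsilon is best, with a gain of 14 points against 10 points for theta and a gap of 3.1 points.

    starting material ⇌ target (K = 4.60, k = 0.0150 /s)
    2 starting material → homo dimer (k = 0.0140 /M/s)
    target ⇌ isomer of the product (K = 1.50, k = 0.00740 /s)

The first view keeps the wait on an untouched pool: for alpha it reckons a fall of 2.9 points, and the flask falls 2.6 points. The flask is not at rest. At 3000 min, ten times the asked time, target stands at 8.58%, down from 25.9% at 300 min. Homo dimer, counted by the starting material it holds, stands at 76.7% at 3000 min, up from 29.5% at 300 min. Isomer of the product over target is 1.50 at 300 min and 1.50 at 3000 min. For the flask left until 20 h, s gives 16.4% target; the simulation gives 15.5%.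

The runs stem from a simulated flask with constants of no real substance, noise included.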